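**Assumptions (one line):** the C6 hemiketal is taken to close spontaneously to the natural (thermodynamic) configuration, and the oxaziridine's sense of induction in the C5 hydroxylation (step 20) is not assigned in advance.

**Numbering used here:** C1 ring ketone, C2 pyran CH–O, C3 CH2, C4 CHMe, C5 CH–O-acyl, C6 hemiketal C, C7 CHOH, C8 THF C(Me), C9/C10 THF CH2, C11 THF CH, C12 CMe2, C13=C14, C15 CHMe. Target: 2R,4R,5R,6R,7S,8R,11S,15S, 13E.

## Retrosynthetic overview

1. Endgame: C7–OTBS removal ⇐ C1 alcohol oxidation ⇐ pyranose hemiketal, formed when the C1/C2 diol is unmasked onto the C6 ketone; the C5 ester comes from acylating an α-hydroxy ketone made by enolate hydroxylation.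
2. 15-membered carbocycle: ring-closing metathesis at C13=C14.
3. Fragment union at C5–C6: West alkyllithium (C1–C5, C14, C15; 10 skeletal C) adds to East aldehyde (C6–C13; 12 skeletal C), then oxidation to the ketone.
4. East: Brown reverse prenylation (C11), Z-enoate by cuprate addition, Sharpless epoxidation and 5-exo epoxide opening (C7, C8, THF). West: bromide-derived Grignard plus an α-PMB-oxy aldehyde from Brown crotylation (C15, then C2 by chelation).
5. Ring order: THF, then the 15-membered carbocycle, then the pyranose hemiketal last.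

## East fragment

**Step 1**
Reactants: 1 pent-4-ynal; 2 3-methylbuta-1,2-diene
Product: 3 (4S)-3,3-dimethyloct-1-en-7-yn-4-ol
Conditions: (+)-Ipc2BH [from (–)-α-pinene], 2, THF, –25 °C; then 1, –78 °C; NaOH, H2O2
Reagents that add atoms: none (the prenyl unit is 2)
Why: Brown asymmetric reverse prenylation; the allylborane from allene hydroboration adds through its γ-carbon in a chair transition state to the Re face of the aldehyde, setting C11 (S) and the CMe2–vinyl unit.

**Step 2**
Reactants: 3
Product: 4 methyl (6S)-6-[(methoxycarbonyl)oxy]-7,7-dimethylnon-8-en-2-ynoate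
Conditions: n-BuLi (2.2 equiv), THF, –78 °C; ClCO2Me (3 equiv), –78 → 0 °C
Reagents that add atoms: methyl chloroformate, COC(=O)Cl (two units)
Why: C-acylation of the lithium acetylide gives the ynoate (adds C6) while O-acylation masks the C11 alkoxide as a methyl carbonate.

**Step 3**
Reactants: 4
Product: 5 methyl (2Z,6S)-6-[(methoxycarbonyl)oxy]-3,7,7-trimethylnona-2,8-dienoate
Conditions: Me2CuLi (1.5 equiv), THF, –78 °C; MeOH quench at –78 °C
Reagents that add atoms: lithium dimethylcuprate, [Li+].C[Cu-]C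
Why: syn-carbocupration of the 2-ynoate with protonation at –78 °C places the ester and the C9 chain cis (Z-C7=C8), the geometry needed for step 5.

**Step 4**
Reactants: 5
Product: 6 (2Z,6S)-3,7,7-trimethylnona-2,8-diene-1,6-diol
Conditions: DIBAL-H (6 equiv), CH2Cl2, –78 → 0 °C
Reagents that add atoms: none
Why: DIBAL 1,2-reduction of the enoate to the allylic alcohol also cleaves the carbonate; the Z-alkene is untouched.

**Step 5**
Reactants: 6
Product: 7 (1R)-1-[(2R,5S)-2-methyl-5-(2-methylbut-3-en-2-yl)oxolan-2-yl]ethane-1,2-diol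
Conditions: Ti(OiPr)4, D-(–)-DIPT, t-BuOOH, 4 Å MS, CH2Cl2, –25 °C; then CSA (cat.), 0 °C → rt
Reagents that add atoms: tert-butyl hydroperoxide, CC(C)(C)OO (one O)
Why: Sharpless asymmetric epoxidation with D-tartrate gives the (2R,3S)-epoxide of the Z-allylic alcohol (not isolated), and 5-exo opening by the C11–OH at tertiary C8 with inversion sets C7 and C8 and the cis-2,5-THF.

**Step 6**
Reactants: 7
Product: 8 tert-butyl{(1R)-1-[(2R,5S)-2-methyl-5-(2-methylbut-3-en-2-yl)oxolan-2-yl]-2-[(triethylsilyl)oxy]ethoxy}dimethylsilane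
Conditions: TESCl (1.05 equiv), imidazole, CH2Cl2, –40 °C; then TBSOTf, 2,6-lutidine, 0 °C (one pot)
Reagents that add atoms: TESCl, CC[Si](Cl)(CC)CC; TBSOTf, CC(C)(C)[Si](C)(C)OS(=O)(=O)C(F)(F)F
Why: sequential silylation uses the large steric difference between the primary C6–OH and the neopentyl-type C7–OH.

**Step 7**
Reactants: 8
Product: 9 (2S)-2-[(tert-butyldimethylsilyl)oxy]-2-[(2R,5S)-2-methyl-5-(2-methylbut-3-en-2-yl)oxolan-2-yl]acetaldehyde
Conditions: (COCl)2, DMSO, CH2Cl2, –78 → –30 °C; then iPr2NEt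
Reagents that add atoms: none
Why: Swern conditions cleave and oxidise a primary TES ether directly to the aldehyde while the secondary TBS ether survives.

## West fragment

**Step 8**
Reactants: 10 (S)-3-bromo-2-methylpropan-1-ol
Product: 11 (S)-(3-bromo-2-methylpropoxy)(tert-butyl)dimethylsilane
Conditions: TBSCl, imidazole, DMF, rt
Reagents that add atoms: TBSCl, CC(C)(C)[Si](C)(C)Cl
Why: standard silylation; the stereocentre from the chiral pool becomes C4.

**Step 9**
Reactants: 12 2,2-dimethoxyacetaldehyde (dried, distilled); 13 (Z)-but-2-ene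
Product: 14 (2R,3S)-1,1-dimethoxy-3-methylpent-4-en-2-ol
Conditions: 13, n-BuLi, KOt-Bu, THF, –45 °C; (+)-Ipc2BOMe [from (–)-α-pinene], –78 °C; BF3·OEt2; 12, –78 °C; NaOH, H2O2
Reagents that add atoms: none (the crotyl unit is 13)
Why: Brown (Z)-crotylboration through a chair transition state gives the syn product by Re-face attack, setting C15 (S) and a temporary C1 carbinol (R) that later steers C2.

**Step 10**
Reactants: 14
Product: 15 1-({[(2R,3S)-1,1-dimethoxy-3-methylpent-4-en-2-yl]oxy}methyl)-4-methoxybenzene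
Conditions: NaH, PMBCl, TBAI (cat.), THF/DMF, 0 °C → rt
Reagents that add atoms: 4-methoxybenzyl chloride, COc1ccc(CCl)cc1
Why: Williamson etherification installs a chelating group that later becomes the diol protecting group.

**Step 11**
Reactants: 15
Product: 16 (2R,3S)-2-[(4-methoxybenzyl)oxy]-3-methylpent-4-enal
Conditions: TsOH·H2O (cat.), acetone/H2O, 50 °C
Reagents that add atoms: water, O
Why: acetal hydrolysis under conditions a PMB ether tolerates; the aldehyde is used at once to avoid α-epimerisation.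

**Step 12**
Reactants: 11; 16
Product: 17 (2R,4R,5R,6S)-1-[(tert-butyldimethylsilyl)oxy]-5-[(4-methoxybenzyl)oxy]-2,6-dimethyloct-7-en-4-ol
Conditions: 11, Mg, THF, 45 °C; then 16, MgBr2·OEt2, CH2Cl2, –78 °C
Reagents that add atoms: none
Why: Cram-chelate Grignard addition to the α-PMB-oxy aldehyde delivers the alkyl group anti to the α-substituent, giving the syn diol derivative and setting C2 (R).

**Step 13**
Reactants: 17
Product: 18 tert-butyl{(2R)-3-[(4R,5R)-5-[(2S)-but-3-en-2-yl]-2-(4-methoxyphenyl)-1,3-dioxolan-4-yl]-2-methylpropoxy}dimethylsilane (acetal-carbon epimers, inconsequential)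
Conditions: DDQ, 4 Å MS, CH2Cl2, 0 °C
Reagents that add atoms: none
Why: anhydrous DDQ oxidation of the PMB ether is trapped by the neighbouring hydroxyl (Oikawa–Yonemitsu), protecting the C1/C2 diol as one acid-labile PMP acetal.

**Step 14**
Reactants: 18
Product: 19 (2R)-3-[(4R,5R)-5-[(2S)-but-3-en-2-yl]-2-(4-methoxyphenyl)-1,3-dioxolan-4-yl]-2-methylpropan-1-ol
Conditions: TBAF, THF, 0 °C → rt
Reagents that add atoms: none
Why: fluoride removes the primary TBS ether; the acetal is inert.

**Step 15**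
Reactants: 19
Product: 20 (4R,5R)-4-[(2S)-but-3-en-2-yl]-5-[(2R)-3-iodo-2-methylpropyl]-2-(4-methoxyphenyl)-1,3-dioxolane
Conditions: I2, PPh3, imidazole, CH2Cl2, 0 °C → rt
Reagents that add atoms: iodine, II
Why: Appel-type iodination of the primary alcohol under imidazole-buffered conditions that spare the acetal.

## Side-chain acid

**Step 16**
Reactants: 21 methyl but-2-ynoate
Product: 22 methyl (2E)-3-methylpent-2-enoate
Conditions: EtMgBr (2 equiv), CuBr·SMe2 (1 equiv), THF, –78 °C; MeOH quench at –78 °C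
Reagents that add atoms: ethylmagnesium bromide, CC[Mg]Br
Why: syn-carbocupration of the ynoate puts ethyl trans to the ester, giving the E-enoate geometrically pure.

**Step 17**
Reactants: 22
Product: 23 (2E)-3-methylpent-2-enoic acid
Conditions: LiOH, THF/H2O, rt; then H3O+
Reagents that add atoms: lithium hydroxide, [Li+].[OH-] (O)
Why: simple saponification.

## Fragment union and endgame

**Step 18**
Reactants: 20; 9
Product: 24 secondary alcohol from C5–C6 coupling: 5-[dioxolanyl of 20]-1-[(tert-butyldimethylsilyl)oxy]-4-methyl-1-[oxolanyl of 9]pentan-2-ol (C6 epimers; all other centres as in 31)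
Conditions: 20, t-BuLi (2.05 equiv), Et2O/pentane, –78 °C; then 9, –78 °C
Reagents that add atoms: none
Why: iodine–lithium exchange gives a primary alkyllithium with no β-leaving group, which adds to the aldehyde; the new C6 carbinol configuration is irrelevant because it is oxidised next.

**Step 19**
Reactants: 24
Product: 25 (1S,4R)-5-[(4R,5R)-5-[(2S)-but-3-en-2-yl]-2-(4-methoxyphenyl)-1,3-dioxolan-4-yl]-1-[(tert-butyldimethylsilyl)oxy]-4-methyl-1-[(2R,5S)-2-methyl-5-(2-methylbut-3-en-2-yl)oxolan-2-yl]pentan-2-one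
Conditions: Dess–Martin periodinane, NaHCO3, CH2Cl2, rt
Reagents that add atoms: none
Why: mild oxidation of the only free hydroxyl converges both epimers to the C6 ketone without touching C7.

**Step 20**
Reactants: 25
Product: 26 (1S,3R,4R)-3-hydroxy analogue of 25 (C5–OH)
Conditions: NaHMDS, THF, –78 °C; (camphorsulfonyl)oxaziridine [whichever enantiomer leads to C5 (R)], –78 °C; NH4Cl
Reagents that add atoms: Davis oxaziridine (adds O), CC1(C)C2CCC13CS(=O)(=O)N4OC34C2
Why: kinetic enolisation occurs at the C5 methylene rather than the hindered C7 methine, and Davis hydroxylation of the Z-enolate is intended to set C5 (R) under reagent control.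

**Step 21**
Reactants: 26; 23
Product: 27 the C5 (2E)-3-methylpent-2-enoate ester of 26
Conditions: EDC·HCl, DMAP, CH2Cl2, 0 °C → rt
Reagents that add atoms: none (the acyl group is 23)
Why: Steglich-type esterification of the only free hydroxyl, run cold to avoid epimerising C5 or deconjugating the enoate.

**Step 22**
Reactants: 27
Product: 28 macrocyclic (13E)-alkene: 15-membered carbocycle with C6 ketone, C5 ester, C7–OTBS, C1/C2 PMP acetal and cis-THF
Conditions: Grubbs II (15 mol%), 1,4-benzoquinone (cat.), toluene (1 mM), 80 °C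
Reagents that add atoms: none (ethylene is lost)
Why: ring-closing metathesis initiates at the C14 vinyl and closes onto the neopentyl C13 vinyl; the enoate side chain is an unreactive trisubstituted alkene and the E-alkene is strongly favoured next to the quaternary carbon.

**Step 23**
Reactants: 28
Product: 29 hemiketal: C2–O–C6 pyranose closed, (1R)-C1–OH free, C7–OTBS
Conditions: AcOH/H2O/THF (4:1:1), 40 °C
Reagents that add atoms: none
Why: acid hydrolysis of the PMP acetal frees the diol, and the C2–OH closes onto the C6 ketone as the six-membered hemiketal (C6 under thermodynamic control), which also distinguishes C2–OH from C1–OH.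

**Step 24**
Reactants: 29
Product: 30 7-O-TBS-tonantzitlolone A
Conditions: Dess–Martin periodinane, NaHCO3, CH2Cl2, 0 °C → rt
Reagents that add atoms: none
Why: the only oxidisable hydroxyl is C1–OH (C6–OH is tertiary, C7 is silylated), and neutral conditions avoid epimerising C15 or conjugating the β,γ-enone.

**Step 25**
Reactants: 30
Product: 31 tonantzitlolone A
Conditions: HF·pyridine, pyridine, THF, 0 °C → rt
Reagents that add atoms: none
Why: buffered fluoride desilylation frees C7–OH without base, so the ester, hemiketal and C15 centre are preserved.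

## Compound list

1 | pent-4-ynal | C#CCCC=O | starting material
2 | 3-methylbuta-1,2-diene | CC(C)=C=C | starting material
3 | (4S)-3,3-dimethyloct-1-en-7-yn-4-ol | C#CCC[C@H](O)C(C)(C)C=C | intermediate
4 | methyl (6S)-6-[(methoxycarbonyl)oxy]-7,7-dimethylnon-8-en-2-ynoate | COC(=O)C#CCC[C@H](OC(=O)OC)C(C)(C)C=C | intermediate
5 | methyl (2Z,6S)-6-[(methoxycarbonyl)oxy]-3,7,7-trimethylnona-2,8-dienoate | COC(=O)/C=C(C)\CC[C@H](OC(=O)OC)C(C)(C)C=C | intermediate
6 | (2Z,6S)-3,7,7-trimethylnona-2,8-diene-1,6-diol | OC/C=C(C)\CC[C@H](O)C(C)(C)C=C | intermediate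
7 | (1R)-1-[(2R,5S)-2-methyl-5-(2-methylbut-3-en-2-yl)oxolan-2-yl]ethane-1,2-diol | OC[C@@H](O)[C@@]1(C)CC[C@H](O1)C(C)(C)C=C | intermediate
8 | 6-O-TES, 7-O-TBS ether of 7 | CC[Si](CC)(CC)OC[C@@H](O[Si](C)(C)C(C)(C)C)[C@@]1(C)CC[C@H](O1)C(C)(C)C=C | intermediate
9 | (2S)-2-[(tert-butyldimethylsilyl)oxy]-2-[(2R,5S)-2-methyl-5-(2-methylbut-3-en-2-yl)oxolan-2-yl]acetaldehyde (East fragment) | O=C[C@@H](O[Si](C)(C)C(C)(C)C)[C@@]1(C)CC[C@H](O1)C(C)(C)C=C | intermediate
10 | (S)-3-bromo-2-methylpropan-1-ol | OC[C@H](C)CBr | starting material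
11 | (S)-(3-bromo-2-methylpropoxy)(tert-butyl)dimethylsilane | CC(C)(C)[Si](C)(C)OC[C@H](C)CBr | intermediate
12 | 2,2-dimethoxyacetaldehyde | COC(OC)C=O | starting material
13 | (Z)-but-2-ene | C/C=C\C | starting material
14 | (2R,3S)-1,1-dimethoxy-3-methylpent-4-en-2-ol | C=C[C@H](C)[C@@H](O)C(OC)OC | intermediate
15 | PMB ether of 14 | C=C[C@H](C)[C@@H](OCc1ccc(OC)cc1)C(OC)OC | intermediate
16 | (2R,3S)-2-[(4-methoxybenzyl)oxy]-3-methylpent-4-enal | C=C[C@H](C)[C@@H](OCc1ccc(OC)cc1)C=O | intermediate
17 | (2R,4R,5R,6S)-1-[(tert-butyldimethylsilyl)oxy]-5-[(4-methoxybenzyl)oxy]-2,6-dimethyloct-7-en-4-ol | CC(C)(C)[Si](C)(C)OC[C@H](C)C[C@@H](O)[C@H](OCc1ccc(OC)cc1)[C@@H](C)C=C | intermediate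
18 | PMP acetal TBS ether (see step 13) | CC(C)(C)[Si](C)(C)OC[C@H](C)C[C@H]1OC(c2ccc(OC)cc2)O[C@@H]1[C@@H](C)C=C | intermediate
19 | (2R)-3-[(4R,5R)-5-[(2S)-but-3-en-2-yl]-2-(4-methoxyphenyl)-1,3-dioxolan-4-yl]-2-methylpropan-1-ol | OC[C@H](C)C[C@H]1OC(c2ccc(OC)cc2)O[C@@H]1[C@@H](C)C=C | intermediate
20 | (4R,5R)-4-[(2S)-but-3-en-2-yl]-5-[(2R)-3-iodo-2-methylpropyl]-2-(4-methoxyphenyl)-1,3-dioxolane (West fragment) | IC[C@H](C)C[C@H]1OC(c2ccc(OC)cc2)O[C@@H]1[C@@H](C)C=C | intermediate
21 | methyl but-2-ynoate | CC#CC(=O)OC | starting material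
22 | methyl (2E)-3-methylpent-2-enoate | CC/C(C)=C/C(=O)OC | intermediate
23 | (2E)-3-methylpent-2-enoic acid | CC/C(C)=C/C(=O)O | intermediate
24 | coupled C6 alcohol (C6 epimers) | C=C[C@H](C)[C@H]1OC(c2ccc(OC)cc2)O[C@@H]1C[C@@H](C)CC(O)[C@@H](O[Si](C)(C)C(C)(C)C)[C@@]1(C)CC[C@H](O1)C(C)(C)C=C | intermediate
25 | C6 ketone | C=C[C@H](C)[C@H]1OC(c2ccc(OC)cc2)O[C@@H]1C[C@@H](C)CC(=O)[C@@H](O[Si](C)(C)C(C)(C)C)[C@@]1(C)CC[C@H](O1)C(C)(C)C=C | intermediate
26 | (5R)-C5-hydroxy C6 ketone | C=C[C@H](C)[C@H]1OC(c2ccc(OC)cc2)O[C@@H]1C[C@@H](C)[C@@H](O)C(=O)[C@@H](O[Si](C)(C)C(C)(C)C)[C@@]1(C)CC[C@H](O1)C(C)(C)C=C | intermediate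
27 | C5 (E)-3-methylpent-2-enoate of 26 | C=C[C@H](C)[C@H]1OC(c2ccc(OC)cc2)O[C@@H]1C[C@@H](C)[C@@H](OC(=O)/C=C(C)/CC)C(=O)[C@@H](O[Si](C)(C)C(C)(C)C)[C@@]1(C)CC[C@H](O1)C(C)(C)C=C | intermediate
28 | macrocyclic (13E)-alkene | O=C1[C@H](OC(=O)/C=C(C)/CC)[C@H](C)C[C@H]2OC(c3ccc(OC)cc3)O[C@@H]2[C@@H](C)/C=C/C(C)(C)[C@@H]2CC[C@@](C)(O2)[C@@H]1O[Si](C)(C)C(C)(C)C | intermediate
29 | hemiketal, C1–OH, C7–OTBS | CC/C(C)=C/C(=O)O[C@@H]1[C@H](C)C[C@H]2O[C@]1(O)[C@@H](O[Si](C)(C)C(C)(C)C)[C@@]1(C)CC[C@H](O1)C(C)(C)/C=C/[C@H](C)[C@H]2O | intermediate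
30 | 7-O-TBS-tonantzitlolone A | CC/C(C)=C/C(=O)O[C@@H]1[C@H](C)C[C@H]2O[C@]1(O)[C@@H](O[Si](C)(C)C(C)(C)C)[C@@]1(C)CC[C@H](O1)C(C)(C)/C=C/[C@H](C)C2=O | intermediate
31 | tonantzitlolone A | CC/C(C)=C/C(=O)O[C@@H]1[C@H](C)C[C@H]2O[C@]1(O)[C@@H](O)[C@@]1(C)CC[C@H](O1)C(C)(C)/C=C/[C@H](C)C2=O | target

## Summary

**Total steps:** 25 (East 7, West 8, acid 2, union and endgame 8).

**Longest linear sequence:** 15 steps (steps 1–7 then 18–25; the West path 9–15 then 18–25 is the same length), which is 60% of the total.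

**Three steps most likely to fail**

1. **Step 20 (C5 hydroxylation).** Facial selectivity on an acyclic dialkyl-ketone enolate may be modest. Fallback: deliberately make the (5S)-alcohol with the oxaziridine enantiomer chosen for that epimer and install the ester by Mitsunobu reaction with 23, which gives the (5R)-ester by inversion instead of retentive acylation.
2. **Step 22 (RCM).** Closing a 15-membered ring onto a neopentyl vinyl group may be slow or give dimers. Fallback: swap the two bond formations — make C13=C14 intermolecularly by Julia–Kocienski olefination (East neopentyl aldehyde plus West C14 tetrazolyl sulfone) and close the ring at C5–C6 by intramolecular SmI2 Barbier addition of the iodide to the C6 aldehyde, then oxidise.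
3. **Step 25 (final desilylation).** The C7 TBS ether sits between two fully substituted carbons and may need forcing conditions the product will not tolerate. Fallback: change the C7 protecting group to PMB (from diol 7 via PMP acetal and regioselective DIBAL opening, then oxidation to the aldehyde) so that the last step is a neutral DDQ deprotection.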